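## Structural features

Isocardopatine (18) is a cyclobutane in which the adjacent methine carbons C1 and C2 each carry a (2,2'-bithiophen-5-yl)ethynyl arm, while C3 and C4 are plain methylenes. The stereodescriptors place both arms on the same ring face, so the compound is cis and, having a mirror plane through the midpoints of C1–C2 and C3–C4, meso (1R,2S). No absolute stereocontrol is therefore needed and every chiral intermediate can be racemic. The only stereochemical problem is the relative configuration of two vicinal stereocentres, and cis is the less stable arrangement, so it has to be made kinetically and never equilibrated. The ring carries no heteroatom and both substituents are attached through sp carbons, which removes the usual handles for building a cyclobutane. Fragile features are the strained ring, the cis-held 1,5-diyne (thermal rearrangement at high temperature), the electron-rich, strongly absorbing bithienylalkynes (light, oxidants, acid) and the volatility of the small diyne core. The key step exploits the fact that the ring-bound sp carbon on C2 is at the oxidation level of a carboxyl carbon: the pattern C2(carboxyl)/C1(alkynyl) joined to C3 is what a 2-diazo-3-alkynylcyclopentanone leaves on ring contraction, and the alkyne on C1 steers the protonation that creates C2.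

## Logic of the disconnections

18 is cut at both C(sp)–C5(thienyl) bonds to give 17 and two equivalents of 16. The cut uses the mirror symmetry, removes both chromophores and leaves an eight-carbon core plus a commercial aryl bromide. The forward step must couple twice without oxidative alkyne dimerisation, and 17 is volatile, so it is traced one C–Si bond further back to 15 and is only ever generated in solution.

15 is cut inside the unsilylated triple bond, its terminal carbon coming from CBr4 through 13 and its ring-bound carbon being the formyl carbon of 12. This differentiates the two arms: one is an alkyne from the outset, the other is a carbonyl carbon. The demand is that 12, whose α-stereocentre is cis to its neighbour, is olefinated under non-basic conditions before it can epimerise.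

12 is related to 10 by adjustment of oxidation level only. The forward reduction has to stop at the aldehyde and be worked up without enolisation.

10 is disconnected at the ring bond C2–C3 and at the ester C–O bond, which leads back to 7 and methanol. Re-joining C3 to the carboxyl carbon turns the strained four-membered ring into a cyclopentanone, whose substitution pattern is easy to build. In the forward direction one photochemical step makes the ring and the second stereocentre. It requires that carbon migration outruns hydride shift, that the enol is protonated anti to the alkynyl group, and that the alkyne substituent is transparent to the light used, hence the silyl group.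

7 is cut at the C=N2 bond and, one stage earlier, at the bond between C2 and a trifluoroacetyl group, giving 6 and then 4. The acyl group is a traceless activator that makes diazo transfer possible at a simple ketone α-carbon. The demand is complete regiocontrol: acylation must occur at C2, between the carbonyl and the substituted carbon, which kinetic deprotonation of the free ketone would not deliver. The enolate 5 is therefore generated from 4, in which the position of the double bond is stored.

4 is cut at the C3–C(sp) bond and at O–Si to give 1 and 2. Conjugate addition makes the only ring-to-alkyne bond that is carried unchanged to the target, and it leaves the enolate double bond between C1 and C2, exactly where the diazo group is needed. The forward step must give 1,4- and not 1,2-addition to an s-trans enone, and the silyl enol ether must survive isolation.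

## Other disconnections considered

Alternative 1: Both ring-to-alkyne bonds are cut and traced to C–B bonds, leading to cis-1,2-bis(pinacolboryl)cyclobutane A2, which comes from syn-diboration of cyclobutene A1 with a diboron reagent and a platinum catalyst such as Pt(PPh3)4.
- Forward key step: each boronic ester would be treated with 1-lithioethenyl N,N-diisopropylcarbamate A3 to form a boronate complex. Iodine triggers a 1,2-metallate shift with retention, followed by boron/iodine elimination, and a lithium amide then expels the carbamate to give cis-1,2-diethynylcyclobutane A4, identical with 17.
- In its favour: the cis relationship is fixed by a syn addition and transferred by stereoretentive migrations, so neither stereocentre is ever next to a carbonyl group. Both arms are made at once, which uses the symmetry of the target fully, and about four operations from A1 would reach 18.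
- Against it: A1 is a low-boiling gas that normally has to be prepared. Two vicinal secondary C–B bonds on a small ring must each form a congested boronate complex beside the other, and exhaustive homologation of such bis(boronates) is thinly precedented, so mono-functionalisation or protodeboronation is plausible. The sequence ends at the same volatile diyne.
- Comparison: on step economy and on stereochemical security this route is better than the chosen plan. The chosen plan is stronger in starting-material availability and in relying on individually well-precedented steps, with its stereochemical risk concentrated in one protonation rather than spread over a double key step.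

Alternative 2: The ring bonds C1–C4 and C2–C3 are cut.
- Forward key step: dichloroketene A6, generated in the flask, adds in a concerted [2+2] fashion to one double bond of cyclohexa-1,4-diene A5 to give cis-8,8-dichlorobicyclo[4.2.0]oct-3-en-7-one A7.
- In its favour: cheap reagents, a scalable and reliable cycloaddition, no light and no diazo compound. The cis ring fusion is enforced and is also the thermodynamic preference of the bicycle, so the relative configuration is at least as secure as in the chosen plan, and arguably more so.
- Against it: the cycloaddition puts a carbonyl group and two chlorines on what become the unsubstituted C3 and C4. These must be erased by reductive dechlorination and deoxygenation to reach cis-bicyclo[4.2.0]oct-3-ene A8. The six-membered ring must then be cleaved to the dialdehyde 2,2'-(cis-cyclobutane-1,2-diyl)diacetaldehyde A9, and each CH2–CHO stub must be converted into a terminal alkyne without change of carbon count, by enol sulfonate formation and elimination, twice. Several intermediates are volatile C8 compounds, and double cycloaddition to A5 has to be suppressed.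
- Comparison: mechanistically the ring construction is more robust than a photochemical contraction, but structurally the functionality arrives on the wrong carbons. Most later steps remove atoms rather than build the target, and the count (about seven to nine steps to 18) is no better than the eight of the chosen plan.

Alternative 3: The bonds C1–C2 and C1–C4 are cut.
- Forward key step: 3-(2,2'-bithiophen-5-yl)prop-2-ynal A10, available from 16, would react with diphenylsulfonium cyclopropylide A11 to give 2-[(2,2'-bithiophen-5-yl)ethynyl]-1-oxaspiro[2.2]pentane A12. With LiBF4 this would open to a propargylic cyclopropylcarbinyl cation and expand to 2-[(2,2'-bithiophen-5-yl)ethynyl]cyclobutan-1-one A13.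
- In its favour: it is convergent, one arm is complete from the start, the ring is reached in two operations, and no diazo compound or photochemistry is involved. On these points it equals or betters the chosen plan.
- Against it: the key step creates no relative stereochemistry, because C2 arrives as a carbonyl carbon. Turning it into a CH–C≡C unit cis to the C1 arm needs either a one-carbon homologation through an aldehyde whose α-centre would drift towards trans, or alkynylation followed by deoxygenation of a tertiary propargylic alcohol through a planar intermediate with no clear facial bias. A13 also has an acidic, propargylic α-hydrogen and could isomerise to an allenyl ketone, A11 may add to A10 in conjugate fashion, and the light- and acid-sensitive bithiophene would be carried through every step.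
- Comparison: it is shorter to the four-membered ring but leaves the decisive cis problem unsolved, whereas the chosen plan sets it in the ring-forming step.

Key step: step 4

Assumption: the target is the cis (meso) isomer, so all intermediates are racemic and drawn as one enantiomer. The precursor 7 and product 10 of the key step are consistent with each other and with the target and need no correction. The design is tightened by storing the enolate regiochemistry in the silyl enol ether 4 and by keeping the triisopropylsilyl group until the last step.

## Route

Step 1
Reactants: 1 (triisopropylsilyl)acetylene; 2 cyclopent-2-en-1-one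
Product: 4 trimethyl({3-[(triisopropylsilyl)ethynyl]cyclopent-1-en-1-yl}oxy)silane (racemic), via alkynylzinc bromide 3 (not isolated)
Conditions: n-BuLi, THF, −78 to 0 °C; ZnBr2, 0 °C; then 2, TMSOTf, Et2O/THF, −40 °C; Et3N quench, cold aq. NaHCO3/pentane
Reagents that add atoms: trimethylsilyl trifluoromethanesulfonate, C[Si](C)(C)OS(=O)(=O)C(F)(F)F
Why: Silyl-triflate-promoted conjugate addition of an alkynylzinc halide to a cyclic enone: TMSOTf activates the s-trans enone, the zinc acetylide attacks C3, and the product is released directly as the C1=C2 silyl enol ether. The C3 stereocentre forms as a racemate, which is all the meso target requires.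

Step 2
Reactants: 4 trimethyl({3-[(triisopropylsilyl)ethynyl]cyclopent-1-en-1-yl}oxy)silane
Product: 6 2-(trifluoroacetyl)-3-[(triisopropylsilyl)ethynyl]cyclopentan-1-one (racemic; largely enolised), via lithium enolate 5 (not isolated)
Conditions: MeLi, THF, 0 °C to rt; then CF3CO2CH2CF3, −78 °C; dil. HCl work-up
Reagents that add atoms: 2,2,2-trifluoroethyl trifluoroacetate, O=C(OCC(F)(F)F)C(F)(F)F
Why: Methyllithium cleaves the O–Si bond to the regiodefined lithium enolate, which cannot equilibrate without a proton source and undergoes Claisen-type C-acylation at C2 (enolate trifluoroacetylation). The triisopropylsilyl alkyne is inert to MeLi.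

Step 3
Reactants: 6 2-(trifluoroacetyl)-3-[(triisopropylsilyl)ethynyl]cyclopentan-1-one
Product: 7 2-diazo-3-[(triisopropylsilyl)ethynyl]cyclopentan-1-one (racemic; one enantiomer drawn)
Conditions: 4-acetamidobenzenesulfonyl azide, Et3N, H2O (1 equiv), MeCN, rt, dark
Reagents that add atoms: 4-acetamidobenzenesulfonyl azide, CC(=O)Nc1ccc(cc1)S(=O)(=O)N=[N+]=[N-]
Why: Deacylative diazo transfer: the enolate of the 1,3-dicarbonyl compound adds to the sulfonyl azide and the adduct collapses with transfer of the trifluoroacetyl group to the sulfonamide nitrogen, leaving the diazo group at C2 between the carbonyl and the alkynyl-bearing carbon. C3 is untouched.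

Step 4
Reactants: 7 2-diazo-3-[(triisopropylsilyl)ethynyl]cyclopentan-1-one
Product: 10 methyl cis-2-[(triisopropylsilyl)ethynyl]cyclobutane-1-carboxylate (racemic; one enantiomer drawn), via cyclobutylidene ketene 8 (not isolated), via ester enol 9 (not isolated)
Conditions: hν (medium-pressure Hg lamp, Pyrex, λ > 300 nm), degassed MeOH, −40 °C
Reagents that add atoms: methanol, CO
Why: Direct irradiation of the cyclic diazoketone, whose diazo and carbonyl groups are locked s-cis, expels N2 with a concerted 1,2-shift of C5 from the carbonyl carbon to the diazo carbon (Wolff rearrangement), giving ketene 8 with the former carbonyl carbon exocyclic. The closest known reaction type is the photochemical Wolff ring contraction of 2-diazocyclopentanones to cyclobutanecarboxylic esters in alcohols. The four-membered ring is closed by ring contraction, not cyclisation: the cyclobutane bond C2–C3 is made by migration while the C1–C5 bond of the cyclopentanone is broken. Methanol adds to the ketene to give ester enol 9, and the new stereocentre arises when 9 is protonated at carbon on the face opposite the neighbouring alkynyl group (substrate control by the adjacent stereocentre), which places ester and alkyne cis under kinetic control. The step needs rearrangement to win over 1,2-hydride shift from C3 and over O–H insertion, which the anti-periplanar alignment of the migrating bond with the departing N2 in the rigid ring and excitation without metal or sensitiser should favour. The sense of contraction is fixed by the position of the diazo group, and low temperature with a neutral medium should sharpen the facial selectivity and prevent later epimerisation. The triisopropylsilyl alkyne does not absorb above 300 nm, so only the diazoketone is excited.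

Step 5
Reactants: 10 methyl cis-2-[(triisopropylsilyl)ethynyl]cyclobutane-1-carboxylate
Product: 12 cis-2-[(triisopropylsilyl)ethynyl]cyclobutane-1-carbaldehyde (racemic), via aluminium hemiacetal 11 (not isolated)
Conditions: i-Bu2AlH (1.1 equiv), CH2Cl2, −78 °C; MeOH quench at −78 °C; aq. potassium sodium tartrate, 0 °C
Reagents that add atoms: none
Why: Partial reduction of a methyl ester with diisobutylaluminium hydride: at −78 °C the tetrahedral aluminium hemiacetal persists and collapses to the aldehyde only on hydrolysis. The near-neutral tartrate work-up avoids enolisation of the cis α-stereocentre, and the aldehyde is used at once.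

Step 6
Reactants: 12 cis-2-[(triisopropylsilyl)ethynyl]cyclobutane-1-carbaldehyde
Product: 13 cis-1-(2,2-dibromoethenyl)-2-[(triisopropylsilyl)ethynyl]cyclobutane (racemic)
Conditions: CBr4, PPh3, Zn, CH2Cl2, rt (ylide preformed); then 12, 0 °C
Reagents that add atoms: carbon tetrabromide, BrC(Br)(Br)Br
Why: Ramirez dibromo-olefination, the first stage of the Corey–Fuchs sequence: the zinc-modified ylide Ph3P=CBr2 is non-basic, so the enolisable cis aldehyde should undergo the Wittig reaction faster than it can epimerise. Once C2 carries an alkene it is no longer acidic.

Step 7
Reactants: 13 cis-1-(2,2-dibromoethenyl)-2-[(triisopropylsilyl)ethynyl]cyclobutane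
Product: 15 cis-1-ethynyl-2-[(triisopropylsilyl)ethynyl]cyclobutane (racemic), via lithium acetylide 14 (not isolated)
Conditions: n-BuLi (2.2 equiv), THF, −78 to 0 °C; then H2O
Reagents that add atoms: none
Why: Second stage of the Corey–Fuchs homologation: bromine–lithium exchange and elimination give the alkyne by a Fritsch–Buttenberg–Wiechell-type 1,2-shift, and a second equivalent of base gives the acetylide, protonated on work-up. Neither ring stereocentre is acidic under these conditions and the silyl alkyne is inert.

Step 8
Reactants: 15 cis-1-ethynyl-2-[(triisopropylsilyl)ethynyl]cyclobutane; 16 5-bromo-2,2'-bithiophene (2.3 equiv)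
Product: 18 isocardopatine [cis-1,2-bis{(2,2'-bithiophen-5-yl)ethynyl}cyclobutane; meso], via cis-1,2-diethynylcyclobutane 17 (not isolated)
Conditions: Bu4NF, THF, 0 °C; then 16, Pd(PPh3)4 (5 mol %), CuI (10 mol %), i-Pr2NH, degassed, 50 °C, dark
Reagents that add atoms: none
Why: Fluoride cleaves the C(sp)–Si bond and the volatile meso diyne is coupled in the same flask in a twofold Sonogashira reaction (oxidative addition of the 2-bromothiophene to zerovalent palladium, copper acetylide transmetalation, reductive elimination). The propargylic ring stereocentres are not affected by amine base at 50 °C, so the cis configuration is carried into the target.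

## Compound list

1 | (triisopropylsilyl)acetylene | C#C[Si](C(C)C)(C(C)C)C(C)C | starting material
2 | cyclopent-2-en-1-one | O=C1C=CCC1 | starting material
3 | bromo[(triisopropylsilyl)ethynyl]zinc (alkynylzinc bromide) | Br[Zn]C#C[Si](C(C)C)(C(C)C)C(C)C | intermediate (not isolated)
4 | trimethyl({3-[(triisopropylsilyl)ethynyl]cyclopent-1-en-1-yl}oxy)silane (racemic) | C[Si](C)(C)OC1=C[C@@H](C#C[Si](C(C)C)(C(C)C)C(C)C)CC1 | intermediate
5 | lithium 3-[(triisopropylsilyl)ethynyl]cyclopent-1-en-1-olate (lithium enolate) | [Li]OC1=C[C@@H](C#C[Si](C(C)C)(C(C)C)C(C)C)CC1 | intermediate (not isolated)
6 | 2-(trifluoroacetyl)-3-[(triisopropylsilyl)ethynyl]cyclopentan-1-one (racemic; C2 not defined, largely enolised) | O=C1CC[C@H](C#C[Si](C(C)C)(C(C)C)C(C)C)C1C(=O)C(F)(F)F | intermediate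
7 | 2-diazo-3-[(triisopropylsilyl)ethynyl]cyclopentan-1-one (racemic) | [N-]=[N+]=C1C(=O)CC[C@@H]1C#C[Si](C(C)C)(C(C)C)C(C)C | intermediate
8 | {2-[(triisopropylsilyl)ethynyl]cyclobutylidene}methanone (cyclobutylidene ketene) | O=C=C1CC[C@@H]1C#C[Si](C(C)C)(C(C)C)C(C)C | intermediate (not isolated)
9 | methoxy{2-[(triisopropylsilyl)ethynyl]cyclobutylidene}methanol (ester enol; alkene geometry not defined) | COC(O)=C1CC[C@@H]1C#C[Si](C(C)C)(C(C)C)C(C)C | intermediate (not isolated)
10 | methyl cis-2-[(triisopropylsilyl)ethynyl]cyclobutane-1-carboxylate (racemic) | COC(=O)[C@@H]1CC[C@@H]1C#C[Si](C(C)C)(C(C)C)C(C)C | intermediate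
11 | diisobutylaluminium hemiacetal of 10 (acetal carbon not defined) | COC(O[Al](CC(C)C)CC(C)C)[C@@H]1CC[C@@H]1C#C[Si](C(C)C)(C(C)C)C(C)C | intermediate (not isolated)
12 | cis-2-[(triisopropylsilyl)ethynyl]cyclobutane-1-carbaldehyde (racemic) | O=C[C@@H]1CC[C@@H]1C#C[Si](C(C)C)(C(C)C)C(C)C | intermediate
13 | cis-1-(2,2-dibromoethenyl)-2-[(triisopropylsilyl)ethynyl]cyclobutane (racemic) | BrC(Br)=C[C@@H]1CC[C@@H]1C#C[Si](C(C)C)(C(C)C)C(C)C | intermediate
14 | lithium acetylide of 15 | [Li]C#C[C@@H]1CC[C@@H]1C#C[Si](C(C)C)(C(C)C)C(C)C | intermediate (not isolated)
15 | cis-1-ethynyl-2-[(triisopropylsilyl)ethynyl]cyclobutane (racemic) | C#C[C@@H]1CC[C@@H]1C#C[Si](C(C)C)(C(C)C)C(C)C | intermediate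
16 | 5-bromo-2,2'-bithiophene | Brc1ccc(-c2cccs2)s1 | starting material
17 | cis-1,2-diethynylcyclobutane (meso) | C#C[C@@H]1CC[C@@H]1C#C | intermediate (not isolated)
18 | isocardopatine, cis-1,2-bis[(2,2'-bithiophen-5-yl)ethynyl]cyclobutane (meso, 1R,2S) | C(#C[C@@H]1CC[C@@H]1C#Cc1ccc(-c2cccs2)s1)c1ccc(-c2cccs2)s1 | target

## Step count and least certain steps

Total step count: 8. Longest linear sequence: 8 steps, from 1 and 2 to 18; 16 enters in the last step.

Step 4 (key step). The most likely failure is poor facial selectivity in the protonation of the ester enol, because an alkyne is a slim directing group, so some trans ester could form. A second danger is the competing 1,2-hydride shift from the propargylic C3–H to the carbene centre. Fallback: set out from 7 and run the photolysis without regard to selectivity. The mixture of 10 and methyl trans-2-[(triisopropylsilyl)ethynyl]cyclobutane-1-carboxylate F1 is deprotonated as a whole with LiN(i-Pr)2 in THF at −78 °C to the common lithium ester enolate F2. This is protonated at −78 °C with a hindered phenol (2,6-di-tert-butyl-4-methylphenol) from the face anti to the alkyne, a contra-thermodynamic kinetic protonation, and the route is rejoined at 10.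

Step 1. Competing 1,2-addition to the carbonyl group, or hydrolysis of the trimethylsilyl enol ether during isolation, would destroy the regiochemical information. Fallback: set out from 1 and 2. Convert 1 with n-BuLi and Me2AlCl into dimethyl[(triisopropylsilyl)ethynyl]alane F3, and add it to 2 in Et2O at −5 °C with a catalyst prepared from Ni(acac)2 and i-Bu2AlH. The dimethylaluminium enolate F4 is silylated in the flask with TMSOTf, rejoining at 4.

Step 2. Incomplete Si–O cleavage, proton transfer between enolate and product (loss of regiochemical integrity) or O-acylation could lower the yield of C2-acylated material. Fallback: set out from 4 and avoid any free enolate. A Mukaiyama-type reaction with HC(OMe)3 and catalytic TMSOTf in CH2Cl2 at −78 °C should give 2-(dimethoxymethyl)-3-[(triisopropylsilyl)ethynyl]cyclopentan-1-one F5. Aqueous acid unmasks 2-(hydroxymethylidene)-3-[(triisopropylsilyl)ethynyl]cyclopentan-1-one F6, and deformylative diazo transfer with 4-acetamidobenzenesulfonyl azide and Et3N rejoins the route at 7.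

Step 5. Over-reduction to the primary alcohol through premature collapse of the aluminium hemiacetal, or epimerisation of the cis aldehyde during work-up, is possible. Fallback: set out from 10 and reduce fully with LiAlH4 in Et2O at 0 °C to {cis-2-[(triisopropylsilyl)ethynyl]cyclobutyl}methanol F7. Oxidation with Dess–Martin periodinane buffered with NaHCO3 in CH2Cl2 at 0 °C rejoins the route at 12.

Step 8. Evaporative loss of the diyne, oxidative alkyne homocoupling to oligomers, or stalling after the first coupling with the moderately reactive bromothiophene may occur. Fallback: set out from 15 and couple the free terminal alkyne first with one equivalent of 16 (Pd(PPh3)4, CuI, i-Pr2NH, 50 °C) to give cis-1-[(2,2'-bithiophen-5-yl)ethynyl]-2-[(triisopropylsilyl)ethynyl]cyclobutane F8. Bu4NF in THF then gives the non-volatile cis-1-[(2,2'-bithiophen-5-yl)ethynyl]-2-ethynylcyclobutane F9, and a second Sonogashira coupling with 16 arrives at 18.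

## Further compounds

F1 | step 4 | methyl trans-2-[(triisopropylsilyl)ethynyl]cyclobutane-1-carboxylate (racemic) | COC(=O)[C@H]1CC[C@@H]1C#C[Si](C(C)C)(C(C)C)C(C)C
F2 | step 4 | lithium ester enolate of 10 and F1 (alkene geometry not defined) | COC(O[Li])=C1CC[C@@H]1C#C[Si](C(C)C)(C(C)C)C(C)C
F3 | step 1 | dimethyl[(triisopropylsilyl)ethynyl]alane | C[Al](C)C#C[Si](C(C)C)(C(C)C)C(C)C
F4 | step 1 | dimethylaluminium 3-[(triisopropylsilyl)ethynyl]cyclopent-1-en-1-olate | C[Al](C)OC1=C[C@@H](C#C[Si](C(C)C)(C(C)C)C(C)C)CC1
F5 | step 2 | 2-(dimethoxymethyl)-3-[(triisopropylsilyl)ethynyl]cyclopentan-1-one (C2 not defined) | COC(OC)C1C(=O)CC[C@@H]1C#C[Si](C(C)C)(C(C)C)C(C)C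
F6 | step 2 | 2-(hydroxymethylidene)-3-[(triisopropylsilyl)ethynyl]cyclopentan-1-one | OC=C1C(=O)CC[C@@H]1C#C[Si](C(C)C)(C(C)C)C(C)C
F7 | step 5 | {cis-2-[(triisopropylsilyl)ethynyl]cyclobutyl}methanol (racemic) | OC[C@@H]1CC[C@@H]1C#C[Si](C(C)C)(C(C)C)C(C)C
F8 | step 8 | cis-1-[(2,2'-bithiophen-5-yl)ethynyl]-2-[(triisopropylsilyl)ethynyl]cyclobutane (racemic) | CC(C)[Si](C#C[C@@H]1CC[C@@H]1C#Cc1ccc(-c2cccs2)s1)(C(C)C)C(C)C
F9 | step 8 | cis-1-[(2,2'-bithiophen-5-yl)ethynyl]-2-ethynylcyclobutane (racemic) | C#C[C@@H]1CC[C@@H]1C#Cc1ccc(-c2cccs2)s1
A1 | alternative 1 | cyclobutene | C1=CCC1
A2 | alternative 1 | cis-1,2-bis(4,4,5,5-tetramethyl-1,3,2-dioxaborolan-2-yl)cyclobutane (meso) | CC1(C)OB(OC1(C)C)[C@@H]1CC[C@@H]1B1OC(C)(C)C(C)(C)O1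
A3 | alternative 1 | 1-lithioethenyl N,N-diisopropylcarbamate | [Li]C(=C)OC(=O)N(C(C)C)C(C)C
A4 | alternative 1 | cis-1,2-diethynylcyclobutane (meso; identical with 17) | C#C[C@@H]1CC[C@@H]1C#C
A5 | alternative 2 | cyclohexa-1,4-diene | C1=CCC=CC1
A6 | alternative 2 | dichloroketene | O=C=C(Cl)Cl
A7 | alternative 2 | cis-8,8-dichlorobicyclo[4.2.0]oct-3-en-7-one (racemic) | C2[C@@H]1C(Cl)(Cl)C(=O)[C@@H]1CC=C2
A8 | alternative 2 | cis-bicyclo[4.2.0]oct-3-ene | C1=CC[C@@H]2CC[C@@H]2C1
A9 | alternative 2 | 2,2'-(cis-cyclobutane-1,2-diyl)diacetaldehyde | O=CC[C@@H]1CC[C@@H]1CC=O
A10 | alternative 3 | 3-(2,2'-bithiophen-5-yl)prop-2-ynal | O=CC#Cc1ccc(-c2cccs2)s1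
A11 | alternative 3 | diphenylsulfonium cyclopropylide | C1C[C-]1[S+](c1ccccc1)c1ccccc1
A12 | alternative 3 | 2-[(2,2'-bithiophen-5-yl)ethynyl]-1-oxaspiro[2.2]pentane (racemic) | C1CC12OC2C#Cc1ccc(-c2cccs2)s1
A13 | alternative 3 | 2-[(2,2'-bithiophen-5-yl)ethynyl]cyclobutan-1-one (racemic) | O=C1CC[C@@H]1C#Cc1ccc(-c2cccs2)s1
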